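**Retrosynthetic overview**
- Target ⇐ hepta-O-methyl ether; the ring A–ring C biaryl bond (six-membered dihydrophenanthrene ring) is closed last by Pd direct arylation of an aryl bromide.
- C9–H and C17–H2 ⇐ reductive excision of a C9–O–C17 oxygen bridge in a 5,10-epoxy-dibenzosuberane; the bridge carries all stereochemical information.
- C16–ring D bond ⇐ anodic, DDQ-mediated benzylic C–H arylation with veratrole on the open face of the bridged bicycle (the new step).
- Seven-membered ring (C9–ring C bond) ⇐ anodic oxidation of an isochroman to its oxocarbenium ion and transannular Friedel–Crafts closure; isochroman (C9–ring B bond) ⇐ oxa-Pictet–Spengler.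
- Chirality: (R)-phenylephrine → (R)-aryloxirane → (S)-1,2-diarylethanol (future C17–O). Ring order: temporary pyran → seven-membered ring → six-membered ring.

Labels: ring A = resorcinol ring, ring B = fused catechol ring, ring C = fused monophenol ring, ring D = pendant catechol; C9 = methine on rings B and C, C8 = its CH2 on ring A, C16 = methine carrying ring D, C17 = CH2 on ring C. Target = (9R,16S), C9–H and C16–H cis.

Assumption: (R)-phenylephrine hydrochloride, (3,4-dimethoxyphenyl)magnesium bromide (THF solution), 2-bromo-3,5-dimethoxybenzaldehyde and veratrole are bought as such.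

**Step 1**
Reactants: 1 (R)-phenylephrine hydrochloride
Product: 3 (R)-2-(3-methoxyphenyl)oxirane, via quaternary ammonium iodide 2 (not isolated)
Conditions: MeI (5 equiv), K2CO3 (4 equiv), MeCN, 40 °C; evaporate; then KOtBu (1.3 equiv), THF, 0 °C → rt
Reagents that add atoms: methyl iodide, CI
Why: Exhaustive methylation (phenol O-methylation, N-quaternisation) and base-induced closure of the β-hydroxy ammonium salt (Hofmann-type intramolecular SN2 at the CH2N carbon) give the aryloxirane; no bond at the carbinol carbon is broken, so the purchased stereocenter (future C17) is retained.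

**Step 2**
Reactants: 3 (R)-2-(3-methoxyphenyl)oxirane; 4 (3,4-dimethoxyphenyl)magnesium bromide
Product: 5 (S)-2-(3,4-dimethoxyphenyl)-1-(3-methoxyphenyl)ethan-1-ol
Conditions: CuI (10 mol%), THF, −40 → −20 °C; then H2O
Reagents that add atoms: none
Why: CuI-catalysed Grignard opening of the monosubstituted epoxide at its CH2 terminus (SN2) installs ring B and C16 without touching the stereocenter, whose descriptor becomes S only through a CIP priority change.

**Step 3**
Reactants: 6 2-bromo-3,5-dimethoxybenzaldehyde
Product: 7 2-bromo-1,5-dimethoxy-3-(2-methoxyethenyl)benzene (E/Z mixture)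
Conditions: Ph3P(CH2OMe)Cl (1.3 equiv), KOtBu (1.3 equiv), THF, 0 °C → rt
Reagents that add atoms: (methoxymethyl)triphenylphosphonium chloride, COC[P+](c1ccccc1)(c1ccccc1)c1ccccc1.[Cl-]
Why: Wittig methoxymethylenation turns the aldehyde into an enol ether that serves as a stable equivalent of the arylacetaldehyde carrying ring A, C8 and C9; no stereocenter is formed.

**Step 4**
Reactants: 5 (S)-2-(3,4-dimethoxyphenyl)-1-(3-methoxyphenyl)ethan-1-ol; 7 2-bromo-1,5-dimethoxy-3-(2-methoxyethenyl)benzene
Product: 8 (1S,3S)-1-(2-bromo-3,5-dimethoxybenzyl)-6,7-dimethoxy-3-(3-methoxyphenyl)isochromane (1,3-cis)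
Conditions: TfOH (5 mol%), CH2Cl2, −20 °C → rt
Reagents that add atoms: none
Why: Oxa-Pictet–Spengler reaction: acid converts enol ether and alcohol into a mixed acetal and then an oxocarbenium ion, which ring B attacks para to a methoxy group to form the C9–ring B bond; the C17 stereocenter directs the usual 1,3-cis (diequatorial) isochroman, which places C9–H axial for the next oxidation.

**Step 5**
Reactants: 8 (1S,3S)-1-(2-bromo-3,5-dimethoxybenzyl)-6,7-dimethoxy-3-(3-methoxyphenyl)isochromane
Product: 9 (5R,10S)-5-(2-bromo-3,5-dimethoxybenzyl)-2,3,8-trimethoxy-10,11-dihydro-5H-5,10-epoxydibenzo[a,d][7]annulene (oxygen bridge C9–O–C17)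
Conditions: divided cell, graphite felt anode, Pt cathode, DDQ (10 mol%), nBu4NPF6 (0.1 M), CH2Cl2–HFIP (9:1), 5 mA cm−2, 2.1 F mol−1, rt
Reagents that add atoms: none
Why: Mediated anodic oxidation (anodically regenerated DDQ abstracts the axial α-oxy benzylic hydride at C9, the established oxidative C–H functionalisation of isochromans) gives an oxocarbenium ion that ring C traps para to its methoxy group in a transannular Friedel–Crafts reaction, forming the C9–ring C bond and the seven-membered ring; because the oxygen stays bound to C17, the quaternary C9 can form only with the bridge on the face dictated by C17.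

**Step 6**
Reactants: 9 the bridged ether above; 10 veratrole (1,2-dimethoxybenzene, 8 equiv)
Product: 11 (5R,10S,11S)-5-(2-bromo-3,5-dimethoxybenzyl)-11-(3,4-dimethoxyphenyl)-2,3,8-trimethoxy-10,11-dihydro-5H-5,10-epoxydibenzo[a,d][7]annulene (ring D on C16 cis to the oxygen bridge)
Conditions: divided cell, graphite felt anode, Pt cathode, DDQ (20 mol%), LiClO4 (0.1 M), CH2Cl2–HFIP (3:1), 3 mA cm−2, 2.3 F mol−1, 0 °C → rt
Reagents that add atoms: none
Why: Proposed new method: anodically regenerated DDQ, activated by HFIP, abstracts the exo hydride at C16 (para to a ring B methoxy group), and the resulting benzylic cation, which cannot eliminate toward the C17 bridgehead, is captured by veratrole at its 4-position from the open convex face, so ring D ends cis to the oxygen bridge (C16 set by the bridged scaffold and hence by C17) while the remaining endo C16–H lies in the cleft and resists over-oxidation; the closest known reaction type is the stoichiometric DDQ cross-dehydrogenative benzylic C–H arylation (oxidative Friedel–Crafts) combined with mediated electrolysis using a catalytic quinone.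

**Step 7**
Reactants: 11 the ring D-bearing bridged ether above
Product: 13 (5S,11S)-5-(2-bromo-3,5-dimethoxybenzyl)-11-(3,4-dimethoxyphenyl)-2,3,8-trimethoxy-10,11-dihydro-5H-dibenzo[a,d][7]annulene (C9–H and C16–H cis; C9 is S here only by CIP priority), via ring-opened C17 alcohol 12 (not isolated)
Conditions: Et3SiH (8 equiv), TFA–CH2Cl2 (1:3), −20 °C, 1 h; then TfOH (0.3 equiv), 0 °C → rt
Reagents that add atoms: none
Why: Ionic hydrogenation: acid ionises the tertiary doubly benzylic C9–O bond and Et3SiH delivers hydride from the face opposite the departing oxygen (still tethered through C17) and ring D, so C8 ends cis to ring D (C9 set by C17 and C16); the freed C17 hydroxyl is then removed by a second silane reduction, whose hydride-shift-assisted ionisation gives the ring B-stabilised C16 cation that is reduced anti to the axial C8 substituent and so returns the same C16 configuration.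

**Step 8**
Reactants: 13 the aryl bromide above
Product: 14 hepta-O-methyl ether of the target (9R,16S; C9–H and C16–H cis)
Conditions: Pd(OAc)2 (10 mol%), PCy3·HBF4 (20 mol%), PivOH (30 mol%), K2CO3 (2.5 equiv), DMA, 120 °C
Reagents that add atoms: none
Why: Intramolecular direct arylation (oxidative addition of zerovalent palladium into the ring A C–Br bond, concerted metalation–deprotonation of the ring C C–H ortho to C9, reductive elimination) closes the six-membered dihydrophenanthrene ring; the competing ring B position is flanked by a methoxy group and would create a methoxy/methoxy bay clash, and neither stereocenter is touched.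

**Step 9**
Reactants: 14 hepta-O-methyl ether of the target
Product: 15 CNP0306974.1 (9R,16S)
Conditions: BBr3 (14 equiv), CH2Cl2, −78 °C → rt; then H2O
Reagents that add atoms: none
Why: BBr3 cleaves all seven aryl methyl ethers (Lewis acid-mediated demethylation); the two benzylic methines carry no leaving group and are not epimerised.

**Compound list**
1 | (R)-phenylephrine hydrochloride | CNC[C@H](O)c1cccc(O)c1.Cl | starting material
2 | (R)-2-hydroxy-2-(3-methoxyphenyl)-N,N,N-trimethylethan-1-aminium iodide | C[N+](C)(C)C[C@H](O)c1cccc(OC)c1.[I-] | intermediate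
3 | (R)-2-(3-methoxyphenyl)oxirane | COc1cccc([C@@H]2CO2)c1 | intermediate
4 | (3,4-dimethoxyphenyl)magnesium bromide | COc1ccc([Mg]Br)cc1OC | starting material
5 | (S)-2-(3,4-dimethoxyphenyl)-1-(3-methoxyphenyl)ethan-1-ol | COc1ccc(C[C@H](O)c2cccc(OC)c2)cc1OC | intermediate
6 | 2-bromo-3,5-dimethoxybenzaldehyde | COc1cc(OC)c(Br)c(C=O)c1 | starting material
7 | 2-bromo-1,5-dimethoxy-3-(2-methoxyethenyl)benzene (E/Z mixture) | COC=Cc1cc(OC)cc(OC)c1Br | intermediate
8 | (1S,3S)-1-(2-bromo-3,5-dimethoxybenzyl)-6,7-dimethoxy-3-(3-methoxyphenyl)isochromane (1,3-cis) | COc1cc(OC)c(Br)c(c1)C[C@@H]1O[C@@H](Cc2cc(OC)c(OC)cc21)c1cccc(OC)c1 | intermediate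
9 | (5R,10S)-5-(2-bromo-3,5-dimethoxybenzyl)-2,3,8-trimethoxy-10,11-dihydro-5H-5,10-epoxydibenzo[a,d][7]annulene (C9 R; C17 S) | COc1cc(OC)c(Br)c(c1)C[C@@]23O[C@@H](Cc4cc(OC)c(OC)cc42)c2cc(OC)ccc23 | intermediate
10 | veratrole (1,2-dimethoxybenzene) | COc1ccccc1OC | starting material
11 | (5R,10S,11S)-5-(2-bromo-3,5-dimethoxybenzyl)-11-(3,4-dimethoxyphenyl)-2,3,8-trimethoxy-10,11-dihydro-5H-5,10-epoxydibenzo[a,d][7]annulene (C9 R; C16 S; C17 S; ring D cis to the bridge) | COc1cc(OC)c(Br)c(c1)C[C@@]23O[C@@H]([C@@H](c4ccc(OC)c(OC)c4)c4cc(OC)c(OC)cc42)c2cc(OC)ccc23 | intermediate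
12 | (5R,10S,11S)-5-(2-bromo-3,5-dimethoxybenzyl)-11-(3,4-dimethoxyphenyl)-2,3,8-trimethoxy-10,11-dihydro-5H-dibenzo[a,d][7]annulen-10-ol (C9 R; C16 S; C17 S) | COc1cc(OC)c(Br)c(c1)C[C@@H]1c3cc(OC)c(OC)cc3[C@H](c3ccc(OC)c(OC)c3)[C@H](O)c3cc(OC)ccc31 | intermediate
13 | (5S,11S)-5-(2-bromo-3,5-dimethoxybenzyl)-11-(3,4-dimethoxyphenyl)-2,3,8-trimethoxy-10,11-dihydro-5H-dibenzo[a,d][7]annulene (C9–H and C16–H cis) | COc1cc(OC)c(Br)c(c1)C[C@@H]1c3cc(OC)c(OC)cc3[C@H](c3ccc(OC)c(OC)c3)Cc3cc(OC)ccc31 | intermediate
14 | hepta-O-methyl ether of CNP0306974.1 (9R,16S) | COc1cc(OC)c2c(c1)C[C@@H]1c3cc(OC)c(OC)cc3[C@H](c3ccc(OC)c(OC)c3)Cc3cc(OC)cc-2c31 | intermediate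
15 | CNP0306974.1 (9R,16S) | Oc1cc(O)c2c(c1)C[C@@H]1c3cc(O)c(O)cc3[C@H](c3ccc(O)c(O)c3)Cc3cc(O)cc-2c31 | target

**Totals**
Total step count: 9. Longest linear sequence: 8 steps (steps 1, 2, 4, 5, 6, 7, 8, 9 from compound 1).

**Three steps most likely to fail**

Step 6 (the new step). Risks are a slow hydride abstraction from a mono-aryl benzylic CH2, a Wagner–Meerwein shift of ring C in the C16 cation, and aryl–aryl coupling of veratrole. The fallback uses known chemistry and sets out from 9. Stoichiometric DDQ (1.5 equiv) in AcOH at 50 °C gives the exo C16 benzylic acetate F1 (the known DDQ benzylic acetoxylation of p-alkoxy alkylarenes). A conventional Lewis acid Friedel–Crafts benzylation of veratrole (5 equiv) with BF3·OEt2 (1.2 equiv) in CH2Cl2 at −40 °C then passes through the same cation and the same exo attack, and comes back to the route at 11.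

Step 7. Risks are hydride delivery to the wrong face of C9, and transannular Friedel–Crafts capture of the C16 cation formed in the second reduction. The fallback sets out from 11. Et3SiH (3 equiv) with BF3·OEt2 (1.5 equiv) in CH2Cl2 at −60 °C cleaves only the tertiary C9–O bond, and alcohol 12 is isolated. Direct arylation under the step 8 conditions then gives the hexacyclic C17 alcohol F2. Hydrogenolysis of the benzylic hydroxyl on the metal surface (H2, 4 atm, Pd(OH)2/C, AcOH–EtOAc), with no free C17 cation, comes back to the route at 14.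

Step 5. The risk is that the ketone-level oxocarbenium ion loses a proton to an enol ether or is over-oxidised before the strained transannular closure. The fallback sets out from 8. Stoichiometric DDQ (1.2 equiv) in CH2Cl2–H2O (10:1) gives, after hydrolysis, the ring-opened hydroxy ketone F3 (open form of the C9 hemiketal). TfOH (1.0 equiv) in HFIP at 0 °C then effects a redox-neutral dehydrative double cyclisation (hemiketal ionisation, Friedel–Crafts by ring C) and comes back to the route at 9.

**Further compounds**
F1 | step 6 | (5S,10R)-5-(2-bromo-3,5-dimethoxybenzyl)-2,3,8-trimethoxy-10,11-dihydro-5H-5,10-epoxydibenzo[a,d][7]annulen-11-yl acetate (acetate exo, cis to the bridge) | COc1cc(OC)c(Br)c(c1)C[C@@]23O[C@@H]([C@@H](OC(C)=O)c4cc(OC)c(OC)cc42)c2cc(OC)ccc23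
F2 | step 7 | hepta-O-methyl ether of the target carrying a hydroxyl on C17 (C9 R; C16 S; C17 S) | COc1cc(OC)c2c(c1)C[C@@H]1c3cc(OC)c(OC)cc3[C@H](c3ccc(OC)c(OC)c3)[C@H](O)c3cc(OC)cc-2c31
F3 | step 5 | 2-(2-bromo-3,5-dimethoxyphenyl)-1-{2-[(2S)-2-hydroxy-2-(3-methoxyphenyl)ethyl]-4,5-dimethoxyphenyl}ethan-1-one | COc1cc(OC)c(Br)c(c1)CC(=O)c1cc(OC)c(OC)cc1C[C@H](O)c1cccc(OC)c1
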